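the same everywhere: D 2.1 mM (held)

|  | Z | L | X | remark |
|---|---|---|---|---|
| cedar | 0.010 M | 0.010 M | 32 µM | run made earlier |
| oak | 0.040 M | 0.040 M | 32 µM | run made earlier |
| elm | 0.020 M | 0.020 M | 16 µM | run made earlier |
| flask | 0.020 M | 0.020 M | 32 µM |  |

| run | time / min | G / % | Z / % |
|---|---|---|---|
| cedar | 4.00 | 10.2 | 38.4 |
| cedar | 10.0 | 27.2 | 25.3 |
| cedar | 20.0 | 40.0 | 7.4 |
| cedar | 30.0 | 47.0 | 2.8 |
| oak | 4.00 | 4.4 | 46.1 |
| oak | 10.0 | 11.1 | 39.4 |
| oak | 20.0 | 18.9 | 28.8 |
| oak | 30.0 | 28.4 | 21.2 |
| elm | 8.00 | 11.7 | 39.3 |
| elm | 15.0 | 23.5 | 27.2 |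
| elm | 25.0 | 34.0 | 17.3 |
| elm | 30.0 | 36.9 | 12.5 |

(readings scatter by 1 percentage point)

- X is single-handed; Z and L are mirror images of each other, charged as a racemate, each of them at the stated concentration
- what was read earlier has a scatter of 1 percentage point, one standard deviation
- at the start none of D is in solution

* apparent order in X when 30% of the Z and L together are converted (percent change of the rate of making G for one percent more X charged)

Read at 10.0 min, the cedar run has made G at a mean rate of 5.44 × 10⁻⁴ M min⁻¹ and the oak run at 8.88 × 10⁻⁴ M min⁻¹; each mean stands in for its curve up to that time. The oak charge of Z is 4.00 times the cedar charge, but the rate is 1.63 times. The flask has the same X, and its charge is the geometric mean of those two, so its rate is put at the geometric mean, 6.95 × 10⁻⁴ M min⁻¹.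

The elm run has the flask's Z with half the X. Its mean rates at 8.00 min and 15.0 min bracket that time, and their geometric mean is 6.05 × 10⁻⁴ M min⁻¹. As read, with the scatter of the readings on it, halving X slows the mean rate by a factor of 1.15.

order in X = ln(rate at full X ÷ rate at half X) ÷ ln(2) = 0.199

This is the halving exponent: the power of two by which the rate falls when X is halved. The scatter of the 4 readings puts about 0.0983 on it. If that factor holds along the whole elm run, which has the flask's charges of Z and L, it stretches the time to any given G from the flask to the elm run by the same factor.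

The forecast gives 0.43, reasoning that “The order in X equals the catalytic share of the resistance”; the reckoning above gives less, 0.199.

    E + X + Z → X + G (k = 93000 M⁻² s⁻¹)
    E + X + L → X + Q (k = 32000 M⁻² s⁻¹)
    2 X ⇌ J (K = 37000 M⁻¹, k = 220 M⁻¹ s⁻¹)
    D ⇌ E, rate k4*(csat - [E]) (kL = 0.0110 s⁻¹)

The flask gives an apparent order in X of 0.21. At 30% conversion of Z and L together, reached in the flask at 12.2 min, 52.8% of the catalyst is J, a form outside the working round (off-cycle). The flask holds G 37.8% at 25.0 min, so the halving exponent places that G in the elm run at 28.7 min; the elm run read G 36.9% at 30.0 min.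

(Readings and results are simulated for substances that don't exist, and the scatter is random.)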